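Rings B and D are cut back to alkynes. In each catechol ring the two adjacent oxygen-bearing carbons C4 and C5 sit between two CH carbons, C3 and C6, opposite the C1–C2 edge that carries the octamethylene chain plus ring C (ring B) or the chain plus H (ring D). C1–C2 is therefore an alkyne and C3–C4–C5–C6 is 2,3-dimethoxybuta-1,3-diene. One cobalt-catalysed twofold [4+2] cycloaddition forms four C–C bonds and both rings as 1,4-cyclohexadienes, one dehydrogenation below the veratroles. Its precursor is a linear diyne in which ring C, carrying its ketone chain with a terminal alkyne, is alkynylated at C3 by the chain of the ring A ketone.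

Key step: step 8

Remark on the chemistry: a free C(sp)–H would quench the aryllithium used for the ketone synthesis, so the alkyne is capped with trimethylsilyl first. The capped ketone 9 then serves twice, as the iodination substrate and, after desilylation, as the alkyne partner. The target has no stereocentre.

Step 1
Reactants: 1 undec-10-ynoic acid
Product: 4 11-(trimethylsilyl)undec-10-ynoic acid, via lithium 11-lithioundec-10-ynoate 2 (not isolated), via trimethylsilyl 11-(trimethylsilyl)undec-10-ynoate 3 (not isolated)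
Conditions: n-BuLi (2.2 equiv), THF, −78 °C; TMSCl (2.5 equiv), −78 °C to rt; 1 M HCl
Reagents that add atoms: chlorotrimethylsilane, C[Si](C)(C)Cl
Why: Double deprotonation gives the carboxylate–acetylide dianion, both sites are silylated, and the acidic work-up cleaves only the labile silyl ester (C-silylation of a lithium acetylide).

Step 2
Reactants: 4 11-(trimethylsilyl)undec-10-ynoic acid
Product: 6 N-methoxy-N-methyl-11-(trimethylsilyl)undec-10-ynamide, via 1-[11-(trimethylsilyl)undec-10-ynoyl]imidazole 5 (not isolated)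
Conditions: CDI (1.1 equiv), CH2Cl2, rt; MeNH(OMe)·HCl (1.3 equiv), rt
Reagents that add atoms: N,O-dimethylhydroxylamine hydrochloride, CNOC.Cl
Why: CDI activates the acid as the acyl imidazolide, which acylates the hydroxylamine under neutral conditions that leave the alkynylsilane untouched (Weinreb amide formation by acyl transfer).

Step 3
Reactants: 6 N-methoxy-N-methyl-11-(trimethylsilyl)undec-10-ynamide; 7 1,3-dimethoxybenzene
Product: 9 1-(2,6-dimethoxyphenyl)-11-(trimethylsilyl)undec-10-yn-1-one, via 2,6-dimethoxyphenyllithium 8 (not isolated)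
Conditions: 7 (1.4 equiv), n-BuLi (1.3 equiv), THF, 0 °C to rt; then 6, −78 to 0 °C; aq. NH4Cl
Reagents that add atoms: none
Why: Directed ortho-metalation between the two methoxy groups gives the 2-lithio arene, and the N-methoxy-N-methylamide holds the adduct as a chelate until work-up, so the ketone forms without over-addition (Weinreb ketone synthesis).

Step 4
Reactants: 9 1-(2,6-dimethoxyphenyl)-11-(trimethylsilyl)undec-10-yn-1-one
Product: 10 1-(3-iodo-2,6-dimethoxyphenyl)-11-(trimethylsilyl)undec-10-yn-1-one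
Conditions: NIS (1.05 equiv), TFA (0.2 equiv), MeCN, 0 °C to rt, dark
Reagents that add atoms: N-iodosuccinimide, O=C1CCC(=O)N1I
Why: Electrophilic aromatic iodination goes to C3, which is ortho to one methoxy group, para to the other and meta to the acyl group; C3 and C5 are equivalent, one equivalent of NIS should stop at the mono-iodide, and without silver or fluoride the alkynylsilane should be spared.

Step 5
Reactants: 9 1-(2,6-dimethoxyphenyl)-11-(trimethylsilyl)undec-10-yn-1-one
Product: 11 1-(2,6-dimethoxyphenyl)undec-10-yn-1-one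
Conditions: K2CO3, MeOH, rt
Reagents that add atoms: none
Why: Methoxide-mediated protodesilylation of an alkynylsilane is fast at room temperature and does not touch the aryl ketone or the methyl ethers.

Step 6
Reactants: 10 1-(3-iodo-2,6-dimethoxyphenyl)-11-(trimethylsilyl)undec-10-yn-1-one; 11 1-(2,6-dimethoxyphenyl)undec-10-yn-1-one
Product: 12 1-{3-[11-(2,6-dimethoxyphenyl)-11-oxoundec-1-yn-1-yl]-2,6-dimethoxyphenyl}-11-(trimethylsilyl)undec-10-yn-1-one
Conditions: PdCl2(PPh3)2 (5 mol%), CuI (10 mol%), Et3N/THF, degassed, rt to 50 °C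
Reagents that add atoms: none
Why: Sonogashira coupling: the aryl iodide adds oxidatively to zerovalent palladium, the copper acetylide of 11 transmetalates, and the silyl cap on 10 rules out self-coupling of the iodide.

Step 7
Reactants: 12 1-{3-[11-(2,6-dimethoxyphenyl)-11-oxoundec-1-yn-1-yl]-2,6-dimethoxyphenyl}-11-(trimethylsilyl)undec-10-yn-1-one
Product: 13 1-{3-[11-(2,6-dimethoxyphenyl)-11-oxoundec-1-yn-1-yl]-2,6-dimethoxyphenyl}undec-10-yn-1-one (diyne holding rings A and C)
Conditions: K2CO3, MeOH/THF, rt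
Reagents that add atoms: none
Why: The same mild protodesilylation as in step 5 frees the terminal alkyne, and the internal aryl alkyl alkyne is inert to it.

Step 8
Reactants: 13 1-{3-[11-(2,6-dimethoxyphenyl)-11-oxoundec-1-yn-1-yl]-2,6-dimethoxyphenyl}undec-10-yn-1-one; 14 2,3-dimethoxybuta-1,3-diene
Product: 15 1-{3-[2-[9-(2,6-dimethoxyphenyl)-9-oxononyl]-4,5-dimethoxycyclohexa-1,4-dien-1-yl]-2,6-dimethoxyphenyl}-9-(4,5-dimethoxycyclohexa-1,4-dien-1-yl)nonan-1-one
Conditions: CoBr2(dppe) (20 mol%), Zn powder (40 mol%), ZnI2 (40 mol%), 14 (6 equiv), CH2Cl2, rt to 40 °C; filtration through basic alumina (Et3N-doped eluent), used crude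
Reagents that add atoms: none
Why: Zn reduces CoBr2(dppe) to a monovalent cobalt species that ZnI2 renders cationic; it binds the s-cis diene and one alkyne, couples them oxidatively to a cobaltacycle and reductively eliminates the 1,4-cyclohexadiene. The closest known reaction type is the cobalt-catalysed neutral Diels–Alder reaction of unactivated terminal and internal alkynes with 1,3-dienes, applied here with an oxygenated diene. Ring B closes by a formal intermolecular [4+2] annulation in which the two diene termini bond to both carbons of the internal aryl alkyl alkyne, and ring D closes in the same mode at the terminal alkyne. No stereocentre is created, and because the diene is symmetric neither alkyne can give regioisomers. The step needs chemoselectivity for cross-cycloaddition over alkyne cyclotrimerisation and diene dimerisation, which the chelating dppe ligand, the excess of diene and the remoteness of the two alkynes from each other should secure, with the aryl ketones and methyl ethers as spectators. The internal alkyne beside the ring C methoxy group is the slower site and sets loading and temperature, and the acid-labile bis(enol ether) is freed from zinc salts on basic alumina and oxidised at once.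

Step 9
Reactants: 15 the bis(4,5-dimethoxycyclohexa-1,4-diene) adduct from step 8
Product: 16 1-{3-[2-[9-(2,6-dimethoxyphenyl)-9-oxononyl]-4,5-dimethoxyphenyl]-2,6-dimethoxyphenyl}-9-(3,4-dimethoxyphenyl)nonan-1-one (giganteone A octamethyl ether)
Conditions: DDQ (2.2 equiv), NaHCO3, toluene, rt
Reagents that add atoms: none
Why: DDQ abstracts hydride from a doubly allylic CH2 of each 1,4-cyclohexadiene and loss of a proton gives the arene (dehydrogenative aromatisation), a process much faster than benzylic oxidation; the NaHCO3 buffer keeps the acidic hydroquinone from protonating the enol ethers.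

Step 10
Reactants: 16 giganteone A octamethyl ether
Product: 17 giganteone A, 1-{3-[2-[9-(2,6-dihydroxyphenyl)-9-oxononyl]-4,5-dihydroxyphenyl]-2,6-dihydroxyphenyl}-9-(3,4-dihydroxyphenyl)nonan-1-one
Conditions: BBr3 (12 equiv), CH2Cl2, −78 °C to rt; MeOH then H2O, 0 °C, under argon
Reagents that add atoms: none
Why: BBr3 coordinates each ether oxygen, helped by chelation at the four ketone-flanked ones, bromide cleaves the O–CH3 bonds and the borates hydrolyse on quench (Lewis-acid aryl methyl ether cleavage); the ketones and saturated chains are inert, and degassed work-up protects the catechols.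

Compound list
1 | undec-10-ynoic acid | C#CCCCCCCCCC(=O)O | starting material
2 | lithium 11-lithioundec-10-ynoate | [Li]C#CCCCCCCCCC(=O)O[Li] | intermediate
3 | trimethylsilyl 11-(trimethylsilyl)undec-10-ynoate | C[Si](C)(C)C#CCCCCCCCCC(=O)O[Si](C)(C)C | intermediate
4 | 11-(trimethylsilyl)undec-10-ynoic acid | C[Si](C)(C)C#CCCCCCCCCC(=O)O | intermediate
5 | 1-[11-(trimethylsilyl)undec-10-ynoyl]imidazole | C[Si](C)(C)C#CCCCCCCCCC(=O)n1ccnc1 | intermediate
6 | N-methoxy-N-methyl-11-(trimethylsilyl)undec-10-ynamide | C[Si](C)(C)C#CCCCCCCCCC(=O)N(C)OC | intermediate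
7 | 1,3-dimethoxybenzene | COc1cccc(OC)c1 | starting material
8 | 2,6-dimethoxyphenyllithium | COc1cccc(OC)c1[Li] | intermediate
9 | 1-(2,6-dimethoxyphenyl)-11-(trimethylsilyl)undec-10-yn-1-one | COc1cccc(OC)c1C(=O)CCCCCCCCC#C[Si](C)(C)C | intermediate
10 | 1-(3-iodo-2,6-dimethoxyphenyl)-11-(trimethylsilyl)undec-10-yn-1-one | COc1ccc(I)c(OC)c1C(=O)CCCCCCCCC#C[Si](C)(C)C | intermediate
11 | 1-(2,6-dimethoxyphenyl)undec-10-yn-1-one | COc1cccc(OC)c1C(=O)CCCCCCCCC#C | intermediate
12 | 1-{3-[11-(2,6-dimethoxyphenyl)-11-oxoundec-1-yn-1-yl]-2,6-dimethoxyphenyl}-11-(trimethylsilyl)undec-10-yn-1-one | COc1cccc(OC)c1C(=O)CCCCCCCCC#Cc1ccc(OC)c(C(=O)CCCCCCCCC#C[Si](C)(C)C)c1OC | intermediate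
13 | 1-{3-[11-(2,6-dimethoxyphenyl)-11-oxoundec-1-yn-1-yl]-2,6-dimethoxyphenyl}undec-10-yn-1-one | COc1cccc(OC)c1C(=O)CCCCCCCCC#Cc1ccc(OC)c(C(=O)CCCCCCCCC#C)c1OC | intermediate
14 | 2,3-dimethoxybuta-1,3-diene | C=C(OC)C(=C)OC | starting material
15 | 1-{3-[2-[9-(2,6-dimethoxyphenyl)-9-oxononyl]-4,5-dimethoxycyclohexa-1,4-dien-1-yl]-2,6-dimethoxyphenyl}-9-(4,5-dimethoxycyclohexa-1,4-dien-1-yl)nonan-1-one | COc1cccc(OC)c1C(=O)CCCCCCCCC1=C(CC(OC)=C(OC)C1)c1ccc(OC)c(C(=O)CCCCCCCCC2=CCC(OC)=C(OC)C2)c1OC | intermediate
16 | 1-{3-[2-[9-(2,6-dimethoxyphenyl)-9-oxononyl]-4,5-dimethoxyphenyl]-2,6-dimethoxyphenyl}-9-(3,4-dimethoxyphenyl)nonan-1-one | COc1cccc(OC)c1C(=O)CCCCCCCCc1cc(OC)c(OC)cc1-c1ccc(OC)c(C(=O)CCCCCCCCc2ccc(OC)c(OC)c2)c1OC | intermediate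
17 | giganteone A | O=C(CCCCCCCCc1cc(O)c(O)cc1-c1ccc(O)c(C(=O)CCCCCCCCc2ccc(O)c(O)c2)c1O)c1c(O)cccc1O | target

Total step count: 10. Longest linear sequence: 9 steps (steps 1, 2, 3, 4, 6, 7, 8, 9, 10; step 5 branches from compound 9).

Steps most likely to fail

Step 8. The hindered internal alkyne beside the ring C methoxy group may not enter the cobaltacycle, so that alkyne cyclotrimerisation takes over, or ZnI2 may strip methanol from the enol ether rings before they can be oxidised. Fallback: both catechol rings are bought as veratrole halides and every aryl–alkyl and aryl–aryl bond is made by Suzuki–Miyaura coupling. The fallback sets out from 2,6-dimethoxyphenyllithium 8 and returns at octamethyl ether 16. Non-8-enoic acid is converted (CDI, MeNH(OMe)·HCl) into N-methoxy-N-methylnon-8-enamide F1, which with 8 gives 1-(2,6-dimethoxyphenyl)non-8-en-1-one F2. One portion of F2 is iodinated (NIS, cat. TFA, MeCN) to 1-(3-iodo-2,6-dimethoxyphenyl)non-8-en-1-one F3. A second portion is hydroborated with 9-BBN to 9-[9-(2,6-dimethoxyphenyl)-9-oxononyl]-9-borabicyclo[3.3.1]nonane F4. This borane is coupled at the C–I bond of 1-bromo-2-iodo-4,5-dimethoxybenzene (PdCl2(dppf), K3PO4, DMF/H2O) to give 9-(2-bromo-4,5-dimethoxyphenyl)-1-(2,6-dimethoxyphenyl)nonan-1-one F5. Miyaura borylation (B2pin2, PdCl2(dppf), KOAc, dioxane) gives 1-(2,6-dimethoxyphenyl)-9-[4,5-dimethoxy-2-(4,4,5,5-tetramethyl-1,3,2-dioxaborolan-2-yl)phenyl]nonan-1-one F6. Coupling of F6 with F3 (Pd(OAc)2, SPhos, K3PO4, toluene/H2O) gives 1-{3-[2-[9-(2,6-dimethoxyphenyl)-9-oxononyl]-4,5-dimethoxyphenyl]-2,6-dimethoxyphenyl}non-8-en-1-one F7. Hydroboration of its terminal alkene with 9-BBN gives the B-alkyl-9-borabicyclo[3.3.1]nonane adduct of F7, F8, which is coupled with 4-bromo-1,2-dimethoxybenzene (PdCl2(dppf), K3PO4) to give 16.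

Step 10. Cleavage of eight ethers may stop at mixtures of partial methyl ethers, and the two free catechol rings may oxidise in air or be lost on silica during isolation. Fallback: the polyphenol is derivatised, purified and then released. The fallback sets out from 16 and returns at 17. After the BBr3 treatment and quench the crude product is acetylated without purification (Ac2O, pyridine, DMAP) to giganteone A octaacetate F9, which is stable to air and chromatography and separable from incompletely demethylated material. Acid-catalysed methanolysis (HCl in degassed MeOH, rt) then gives 17 without exposing the catechols to base.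

Step 6. Copper-mediated oxidative dimerisation of alkyne 11 may outrun a slow oxidative addition at the electron-rich, ortho-methoxy iodide 10. Fallback: the aryl–alkynyl bond is made by Stille coupling, with no copper and no free alkyne present. The fallback sets out from 11 and returns at 12. Alkyne 11 is stannylated under neutral conditions (Bu3SnOMe, cat. ZnBr2, THF) to 1-(2,6-dimethoxyphenyl)-11-(tributylstannyl)undec-10-yn-1-one F10, which is coupled with iodide 10 (Pd(PPh3)4, toluene, 80 °C) to give 12.

Further compounds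
F1 | step 8 | N-methoxy-N-methylnon-8-enamide | C=CCCCCCCC(=O)N(C)OC
F2 | step 8 | 1-(2,6-dimethoxyphenyl)non-8-en-1-one | COc1cccc(OC)c1C(=O)CCCCCCC=C
F3 | step 8 | 1-(3-iodo-2,6-dimethoxyphenyl)non-8-en-1-one | COc1ccc(I)c(OC)c1C(=O)CCCCCCC=C
F4 | step 8 | 9-[9-(2,6-dimethoxyphenyl)-9-oxononyl]-9-borabicyclo[3.3.1]nonane | COc1cccc(OC)c1C(=O)CCCCCCCCB1C2CCCC1CCC2
F5 | step 8 | 9-(2-bromo-4,5-dimethoxyphenyl)-1-(2,6-dimethoxyphenyl)nonan-1-one | COc1cccc(OC)c1C(=O)CCCCCCCCc1cc(OC)c(OC)cc1Br
F6 | step 8 | 1-(2,6-dimethoxyphenyl)-9-[4,5-dimethoxy-2-(4,4,5,5-tetramethyl-1,3,2-dioxaborolan-2-yl)phenyl]nonan-1-one | COc1cccc(OC)c1C(=O)CCCCCCCCc1cc(OC)c(OC)cc1B1OC(C)(C)C(C)(C)O1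
F7 | step 8 | 1-{3-[2-[9-(2,6-dimethoxyphenyl)-9-oxononyl]-4,5-dimethoxyphenyl]-2,6-dimethoxyphenyl}non-8-en-1-one | COc1cccc(OC)c1C(=O)CCCCCCCCc1cc(OC)c(OC)cc1-c1ccc(OC)c(C(=O)CCCCCCC=C)c1OC
F8 | step 8 | 9-(9-borabicyclo[3.3.1]nonan-9-yl)-1-{3-[2-[9-(2,6-dimethoxyphenyl)-9-oxononyl]-4,5-dimethoxyphenyl]-2,6-dimethoxyphenyl}nonan-1-one | COc1cccc(OC)c1C(=O)CCCCCCCCc1cc(OC)c(OC)cc1-c1ccc(OC)c(C(=O)CCCCCCCCB2C3CCCC2CCC3)c1OC
F9 | step 10 | giganteone A octaacetate | O=C(CCCCCCCCc1cc(OC(C)=O)c(OC(C)=O)cc1-c1ccc(OC(C)=O)c(C(=O)CCCCCCCCc2ccc(OC(C)=O)c(OC(C)=O)c2)c1OC(C)=O)c1c(OC(C)=O)cccc1OC(C)=O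
F10 | step 6 | 1-(2,6-dimethoxyphenyl)-11-(tributylstannyl)undec-10-yn-1-one | COc1cccc(OC)c1C(=O)CCCCCCCCC#C[Sn](CCCC)(CCCC)CCCC
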